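At late times the two earlier runs stood at nearly the same share of their charge, 35.7 % in the south run and 35.4 % in the north-east run, so the late readings told me little about how quickly a charge is used. The early readings told me more.

| flask | solid substrate | remark | time |
|---|---|---|---|
| south | 1.3 M | run made earlier |  |
| north-east | 3 M | run made earlier |  |
| flask | 2.0 M |  | 25 h |

| south: time / h | south: target / % | north-east: time / h | north-east: target / % |
|---|---|---|---|
| 0.667 | 18.4 | 0.667 | 7.6 |
| 2.00 | 39.4 | 2.00 | 21.3 |
| 5.00 | 36.0 | 5.00 | 36.0 |
| 15.0 | 35.7 | 15.0 | 35.4 |

(each reading ± 0.3 percentage points)

- solid, in amounts per volume of the solution: solid substrate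
- at the start none of the solid substrate is in solution

1. when, up to 25 h, the flask holds most target
2. the amount of target, in percent of the solid substrate charged, at that time
3. the first time at which target reaches 12 %, in the same percent

After 0.667 h the south run held 0.239 M of target and the north-east run 0.228 M, although their charges were 1.3 M and 3 M. My bench rule was therefore that, at charges like these, target is first made at one steady pace (zero order in the charge, as it is called), and these two readings gave 0.350 M h⁻¹. From this I took the turnover time, the hours this pace needs to make target equal to the whole charge: for the new flask, 5.71 h. Hours divided by the turnover time give a count, and the rule says that this count is the percent of target.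

I looked for the border at 2.00 h. The north-east run had a count of 23.3 % and read 21.3 %, a ratio of 0.912. The south run had a count of 53.8 % and read 39.4 %, a ratio of 0.732, so the rule had clearly failed there. The asked 12 % lies lower than that north-east reading, so I reckoned it at 0.685 h. The north-east run read 36.0 % at a count of 58.4 %, close to its last reading, so I estimated the new flask's peak to come before 3.33 h, and I could not count its height.

The forecast said 2.9 h, 44 % and 0.69 h, on the ground that the rate “barely depends on loading at early times”.

The flask held its most target, 38.9 %, at 2.59 h, and reached 12 % at 0.692 h.

    starting material ⇌ target (K = 14.0, k = 6.90 × 10⁻⁴ s⁻¹)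
    starting material ⇌ isomer of the product (K = 24.0, k = 7.90 × 10⁻⁵ s⁻¹)
    target ⇌ isomer of the product (k = 5.30 × 10⁻⁴ s⁻¹)
    solid substrate ⇌ starting material, rate k4*(cs4 - [starting material]) while solid is left; crystals form when [starting material] > cs4 (solubility = 0.850 M, k = 4.20 × 10⁻⁴ s⁻¹)

That peak lay 5.1 percentage points below the forecast, and at twice the best time, 5.18 h, the flask held 35.9 %. The peak came at a count of 45.4 %. With twice the solid substrate the turnover time is 11.4 h, and that flask's best time of 5.23 h is a count of 45.8 %.

The data were computed from invented constants; the scatter is artificial.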